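**Retrosynthetic overview**

1. Target 19 comes from global deacylation of 18. The flavone C2–aryl bond of 18 is made by Negishi coupling of the C2-zincated chromone 7 (rings A and C) with aryl bromide 16 (ring B).
2. The dihydrobenzofuranol of 16 comes from ring contraction of a 2,2-dimethylchroman: the aryl ether oxygen shifts from C2 to C3 in triflate 15 and water captures the CMe2 cation.
3. Triflate 15 comes from trans acetolysis of the (3R,4R)-chromene oxide 13, which sets both stereocentres. Epoxide 13 comes from Jacobsen epoxidation of chromene 12, built from 4-bromophenol, prenyl bromide and 3-methylbut-2-enal.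
4. Chromone 7 comes from resorcinol by C-acetylation, pivaloylation, ketone-directed C–H hydroxylation (third oxygen of ring A) and one-carbon annulation.
5. Ring order: pyranone ring C on ring A (step 4); pyran ring on ring B (step 6); pyran contracted to the dihydrofuran (step 9); the two halves joined (step 10).

Assumption: the (R,R)-enantiomer of the manganese salen catalyst gives the (3R,4R)-oxide of 12, as with other 2,2-dimethyl-2H-chromenes; if the sense were opposite, the (S,S)-catalyst would be used.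

**Step 1**
Reactants: 1 resorcinol
Product: 2 1-(2,4-dihydroxyphenyl)ethan-1-one
Conditions: AcOH, ZnCl2, 140 °C
Reagents that add atoms: acetic acid, CC(=O)O
Why: Nencki reaction (Friedel–Crafts C-acylation); the zinc-activated acid acylates resorcinol at C4, which is ortho to one hydroxyl, para to the other and unhindered.

**Step 2**
Reactants: 2 1-(2,4-dihydroxyphenyl)ethan-1-one
Product: 3 4-acetyl-1,3-phenylene bis(2,2-dimethylpropanoate)
Conditions: PivCl, Et3N, DMAP (cat.), CH2Cl2, 0 °C → rt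
Reagents that add atoms: pivaloyl chloride, CC(C)(C)C(Cl)=O
Why: DMAP-catalysed O-acylation of both phenols gives esters that are expected to survive the acidic oxidising medium of step 3 and the zinc amide base of step 10.

**Step 3**
Reactants: 3 4-acetyl-1,3-phenylene bis(2,2-dimethylpropanoate)
Product: 5 4-acetyl-5-hydroxy-1,3-phenylene bis(2,2-dimethylpropanoate), via aryl trifluoroacetate 4 (not isolated)
Conditions: [RuCl2(p-cymene)]2 (2.5 mol %), PhI(OCOCF3)2, CF3CO2H/(CF3CO)2O, 80 °C; then H2O/THF, rt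
Reagents that add atoms: [bis(trifluoroacetoxy)iodo]benzene, O=C(OI(OC(=O)C(F)(F)F)c1ccccc1)C(F)(F)F; trifluoroacetic acid, OC(=O)C(F)(F)F
Why: ketone-directed ruthenium-catalysed ortho C–H oxygenation; cycloruthenation occurs at the only C–H ortho to the acetyl group, the hypervalent iodine reagent oxidises the metallacycle, C–O reductive elimination gives trifluoroacetate 4, and water cleaves it while the pivalates stay.

**Step 4**
Reactants: 5 4-acetyl-5-hydroxy-1,3-phenylene bis(2,2-dimethylpropanoate)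
Product: 7 4-oxo-4H-chromene-5,7-diyl bis(2,2-dimethylpropanoate), via enaminone 6 (not isolated)
Conditions: Me2NCH(OMe)2, toluene, 90 °C; then AcOH, 60 °C
Reagents that add atoms: N,N-dimethylformamide dimethyl acetal, COC(OC)N(C)C
Why: enaminone route to chromones; the acetyl methyl condenses with the amide acetal and the free ortho hydroxyl then adds to the enaminone and expels dimethylamine, closing ring C.

**Step 5**
Reactants: 8 4-bromophenol; 9 1-bromo-3-methylbut-2-ene
Product: 10 4-bromo-2-(3-methylbut-2-en-1-yl)phenol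
Conditions: NaH, toluene, 0 °C → rt
Reagents that add atoms: none
Why: ortho-selective C-alkylation of a sodium phenoxide in a non-polar solvent, where the tight ion pair delivers the allylic bromide to the ortho carbon; the para position is blocked by bromine.

**Step 6**
Reactants: 10 4-bromo-2-(3-methylbut-2-en-1-yl)phenol; 11 3-methylbut-2-enal
Product: 12 6-bromo-2,2-dimethyl-8-(3-methylbut-2-en-1-yl)-2H-chromene
Conditions: PhB(OH)2, AcOH (cat.), toluene, reflux (Dean–Stark)
Reagents that add atoms: none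
Why: boronic acid-templated ortho-hydroxyalkylation of the phenol by the enal, loss of water to an ortho-quinone methide and oxa-6π electrocyclisation (2H-chromene annulation) at the one free ortho position.

**Step 7**
Reactants: 12 6-bromo-2,2-dimethyl-8-(3-methylbut-2-en-1-yl)-2H-chromene
Product: 13 (3R,4R)-6-bromo-3,4-epoxy-2,2-dimethyl-8-(3-methylbut-2-en-1-yl)-3,4-dihydro-2H-chromene
Conditions: (R,R)-[N,N′-bis(3,5-di-tert-butylsalicylidene)-1,2-cyclohexanediaminato]manganese chloride (2 mol %), 4-phenylpyridine N-oxide, aq. NaOCl (pH 11.3), CH2Cl2, 0 °C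
Reagents that add atoms: sodium hypochlorite, [Na+].[O-]Cl
Why: Jacobsen–Katsuki epoxidation; the cis, aryl-conjugated alkene of a 2,2-dimethylchromene is the best substrate class for this catalyst, which sets both stereocentres as (3R,4R) by face-selective oxygen transfer, while the isolated trisubstituted prenyl alkene reacts much more slowly.

**Step 8**
Reactants: 13 (3R,4R)-6-bromo-3,4-epoxy-2,2-dimethyl-8-(3-methylbut-2-en-1-yl)-3,4-dihydro-2H-chromene
Product: 14 (3R,4S)-6-bromo-3-hydroxy-2,2-dimethyl-8-(3-methylbut-2-en-1-yl)-3,4-dihydro-2H-chromen-4-yl acetate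
Conditions: AcOH, NaOAc, 40 °C
Reagents that add atoms: acetic acid, CC(=O)O
Why: buffered anti (SN2-type) acetolysis of the epoxide at the benzylic C4 (C3 is neopentyl-like and shielded); inversion at C4 gives 4S, C3 keeps 3R, so the product is the trans hydroxy acetate.

**Step 9**
Reactants: 14 (3R,4S)-6-bromo-3-hydroxy-2,2-dimethyl-8-(3-methylbut-2-en-1-yl)-3,4-dihydro-2H-chromen-4-yl acetate
Product: 16 (2S,3S)-5-bromo-2-(2-hydroxypropan-2-yl)-7-(3-methylbut-2-en-1-yl)-2,3-dihydro-1-benzofuran-3-yl acetate, via secondary triflate 15 (not isolated)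
Conditions: Tf2O, 2,6-lutidine (3 equiv), CH2Cl2, −78 → −40 °C; then acetone/H2O (4:1), −40 → 40 °C
Reagents that add atoms: water, O; trifluoromethanesulfonic anhydride, O=S(=O)(OS(=O)(=O)C(F)(F)F)C(F)(F)F (its triflyl group is in 15 only)
Why: Proposed new method: a water-terminated, stereospecific 1,2-aryloxy shift (ring contraction) of a trans-4-acyloxy-2,2-dimethylchroman-3-yl triflate; in the favoured diequatorial half-chair of 15 the C3–OTf bond is antiperiplanar to the O1–C2 bond, so O1 displaces triflate from the rear with inversion at C3 and the resulting aryloxiranium ion/tertiary CMe2 cation is captured by water, while C4 (the new C3) is untouched, which converts the (3R,4S)-chroman into the (2S,3S) trans-dihydrobenzofuran; acetoxonium participation and methyl shift need the diaxial conformer, which the syn-axial methyl/acetoxy contact disfavours, and aryl migration would give a destabilised α-acetoxy cation; the closest known reactions are the dehydrative or fluorinative ring contraction of 4-unsubstituted 3-hydroxy-2,2-dimethylchromans to 2-isopropenyl- or 2-(2-fluoropropan-2-yl)-2,3-dihydrobenzofurans on hydroxyl activation (DAST, SOCl2, Mitsunobu conditions) and the ring contraction of equatorial pyranoside 2-triflates.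

**Step 10**
Reactants: 7 4-oxo-4H-chromene-5,7-diyl bis(2,2-dimethylpropanoate); 16 (2S,3S)-5-bromo-2-(2-hydroxypropan-2-yl)-7-(3-methylbut-2-en-1-yl)-2,3-dihydro-1-benzofuran-3-yl acetate
Product: 18 2-[(2S,3S)-3-acetoxy-2-(2-hydroxypropan-2-yl)-7-(3-methylbut-2-en-1-yl)-2,3-dihydro-1-benzofuran-5-yl]-4-oxo-4H-chromene-5,7-diyl bis(2,2-dimethylpropanoate), via chromon-2-ylzinc chloride 17 (not isolated)
Conditions: 7 (1.6 equiv), TMPZnCl·LiCl, THF, 25 °C; then 16, Pd(OAc)2 (4 mol %), SPhos (8 mol %), THF, 40 °C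
Reagents that add atoms: TMPZnCl·LiCl, CC1(C)CCCC(C)(C)N1[Zn]Cl.[Li+].[Cl-] (zinc and chloride are in 17 only)
Why: the magnesium-free TMP zinc base metalates chromones at C2, the most acidic C–H, without touching aryl esters, and Negishi cross-coupling of the resulting heteroarylzinc with the aryl bromide under Pd(OAc)2/SPhos outpaces protonation by the tertiary hydroxyl; no stereocentre is involved.

**Step 11**
Reactants: 18 2-[(2S,3S)-3-acetoxy-2-(2-hydroxypropan-2-yl)-7-(3-methylbut-2-en-1-yl)-2,3-dihydro-1-benzofuran-5-yl]-4-oxo-4H-chromene-5,7-diyl bis(2,2-dimethylpropanoate)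
Product: 19 5,7-dihydroxy-2-[(2S,3S)-3-hydroxy-2-(2-hydroxypropan-2-yl)-7-(3-methylbut-2-en-1-yl)-2,3-dihydro-1-benzofuran-5-yl]-4H-chromen-4-one
Conditions: K2CO3, MeOH, rt; then aq. HCl to pH 5
Reagents that add atoms: none
Why: Zemplén-type methanolysis removes the two aryl pivalates and the benzylic acetate by acyl–oxygen cleavage, so neither stereocentre is touched and the prenyl group, tertiary alcohol and flavone are inert to the mild base.

**Compound list**

1 | benzene-1,3-diol (resorcinol) | Oc1cccc(O)c1 | starting material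
2 | 1-(2,4-dihydroxyphenyl)ethan-1-one | CC(=O)c1ccc(O)cc1O | intermediate
3 | 4-acetyl-1,3-phenylene bis(2,2-dimethylpropanoate) | CC(=O)c1ccc(OC(=O)C(C)(C)C)cc1OC(=O)C(C)(C)C | intermediate
4 | 2-acetyl-3,5-bis(2,2-dimethylpropanoyloxy)phenyl trifluoroacetate | CC(=O)c1c(OC(=O)C(F)(F)F)cc(OC(=O)C(C)(C)C)cc1OC(=O)C(C)(C)C | intermediate
5 | 4-acetyl-5-hydroxy-1,3-phenylene bis(2,2-dimethylpropanoate) | CC(=O)c1c(O)cc(OC(=O)C(C)(C)C)cc1OC(=O)C(C)(C)C | intermediate
6 | 4-[(2E)-3-(dimethylamino)prop-2-enoyl]-5-hydroxy-1,3-phenylene bis(2,2-dimethylpropanoate) | CN(C)/C=C/C(=O)c1c(O)cc(OC(=O)C(C)(C)C)cc1OC(=O)C(C)(C)C | intermediate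
7 | 4-oxo-4H-chromene-5,7-diyl bis(2,2-dimethylpropanoate) | O=c1ccoc2cc(OC(=O)C(C)(C)C)cc(OC(=O)C(C)(C)C)c12 | intermediate
8 | 4-bromophenol | Oc1ccc(Br)cc1 | starting material
9 | 1-bromo-3-methylbut-2-ene (prenyl bromide) | CC(C)=CCBr | starting material
10 | 4-bromo-2-(3-methylbut-2-en-1-yl)phenol | CC(C)=CCc1cc(Br)ccc1O | intermediate
11 | 3-methylbut-2-enal | CC(C)=CC=O | starting material
12 | 6-bromo-2,2-dimethyl-8-(3-methylbut-2-en-1-yl)-2H-chromene | CC(C)=CCc1cc(Br)cc2C=CC(C)(C)Oc12 | intermediate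
13 | (3R,4R)-6-bromo-3,4-epoxy-2,2-dimethyl-8-(3-methylbut-2-en-1-yl)-3,4-dihydro-2H-chromene | CC(C)=CCc1cc(Br)cc2c1OC(C)(C)[C@@H]3O[C@H]23 | intermediate
14 | (3R,4S)-6-bromo-3-hydroxy-2,2-dimethyl-8-(3-methylbut-2-en-1-yl)-3,4-dihydro-2H-chromen-4-yl acetate | CC(C)=CCc1cc(Br)cc2c1OC(C)(C)[C@H](O)[C@H]2OC(C)=O | intermediate
15 | (3R,4S)-6-bromo-2,2-dimethyl-8-(3-methylbut-2-en-1-yl)-3-[(trifluoromethanesulfonyl)oxy]-3,4-dihydro-2H-chromen-4-yl acetate | CC(C)=CCc1cc(Br)cc2c1OC(C)(C)[C@H](OS(=O)(=O)C(F)(F)F)[C@H]2OC(C)=O | intermediate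
16 | (2S,3S)-5-bromo-2-(2-hydroxypropan-2-yl)-7-(3-methylbut-2-en-1-yl)-2,3-dihydro-1-benzofuran-3-yl acetate | CC(C)=CCc1cc(Br)cc2c1O[C@H](C(C)(C)O)[C@H]2OC(C)=O | intermediate
17 | [5,7-bis(2,2-dimethylpropanoyloxy)-4-oxo-4H-chromen-2-yl]zinc chloride–lithium chloride | Cl[Zn]c1cc(=O)c2c(OC(=O)C(C)(C)C)cc(OC(=O)C(C)(C)C)cc2o1.[Li+].[Cl-] | intermediate
18 | 2-[(2S,3S)-3-acetoxy-2-(2-hydroxypropan-2-yl)-7-(3-methylbut-2-en-1-yl)-2,3-dihydro-1-benzofuran-5-yl]-4-oxo-4H-chromene-5,7-diyl bis(2,2-dimethylpropanoate) | CC(C)=CCc1cc(-c2cc(=O)c3c(OC(=O)C(C)(C)C)cc(OC(=O)C(C)(C)C)cc3o2)cc2c1O[C@H](C(C)(C)O)[C@H]2OC(C)=O | intermediate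
19 | 5,7-dihydroxy-2-[(2S,3S)-3-hydroxy-2-(2-hydroxypropan-2-yl)-7-(3-methylbut-2-en-1-yl)-2,3-dihydro-1-benzofuran-5-yl]-4H-chromen-4-one | CC(C)=CCc1cc(-c2cc(=O)c3c(O)cc(O)cc3o2)cc2c1O[C@H](C(C)(C)O)[C@H]2O | target

**Step count and risks**

Total step count: 11. Longest linear sequence: 7 (steps 5, 6, 7, 8, 9, 10, 11).

The three steps most likely to fail:

Step 9, the proposed new ring contraction. The risks are acetoxonium participation giving cis hydroxy acetates of the chroman, aryl migration to a dihydrobenzofuran-3-carbaldehyde, and loss of a proton from the tertiary cation to the isopropenyl compound. The fallback uses known chemistry and no rearrangement; it sets out from phenol 10 and comes back to the route at 16. Magnesium-mediated ortho-formylation of 10 (MgCl2, Et3N, paraformaldehyde, MeCN, reflux) gives 5-bromo-2-hydroxy-3-(3-methylbut-2-en-1-yl)benzaldehyde F1. O-Alkylation with chloroacetone (K2CO3, acetone) gives 5-bromo-3-(3-methylbut-2-en-1-yl)-2-(2-oxopropoxy)benzaldehyde F2. The (S)-proline-catalysed intramolecular 5-enolexo aldol reaction (DMF, rt), a known entry to cis-2-acyl-3-hydroxy-2,3-dihydrobenzofurans, closes the furan ring and gives 1-[(2S,3R)-5-bromo-3-hydroxy-7-(3-methylbut-2-en-1-yl)-2,3-dihydro-1-benzofuran-2-yl]ethan-1-one F3. Addition of MeMgCl/CeCl3 (THF, −78 °C) to the methyl ketone gives (2S,3R)-5-bromo-2-(2-hydroxypropan-2-yl)-7-(3-methylbut-2-en-1-yl)-2,3-dihydro-1-benzofuran-3-ol F4. Mitsunobu inversion of the benzylic alcohol with acetic acid (PPh3, DIAD, THF, 0 °C) converts the cis (3R) alcohol into the trans (3S) acetate 16.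

Step 10, the zincation and Negishi coupling. The risks are metalation of 7 at C3 instead of C2 (to be checked by an iodine quench), sluggish zincation next to the 5-pivalate, and protonation of the zinc reagent by the tertiary alcohol of 16. The fallback changes the polarity of the coupling; it sets out from 16 and comes back at 18. Borylation of 16 (B2(OH)4, Pd(OAc)2/XPhos, KOAc, EtOH, 80 °C) gives [(2S,3S)-3-acetoxy-2-(2-hydroxypropan-2-yl)-7-(3-methylbut-2-en-1-yl)-2,3-dihydro-1-benzofuran-5-yl]boronic acid F5. Conjugate addition of F5 to chromone 7 catalysed by Pd(OCOCF3)2/2,2′-bipyridine (divalent palladium, aqueous AcOH/dioxane, 60 °C) gives the flavanone 2-[(2S,3S)-3-acetoxy-2-(2-hydroxypropan-2-yl)-7-(3-methylbut-2-en-1-yl)-2,3-dihydro-1-benzofuran-5-yl]-4-oxo-3,4-dihydro-2H-chromene-5,7-diyl bis(2,2-dimethylpropanoate) F6 as both epimers at the flavanone carbon. Aerobic dehydrogenation (Pd(OCOCF3)2, DMSO, O2, 80 °C) removes that centre and gives 18.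

Step 3, the C–H hydroxylation. The risks are a twisted, ortho-substituted acetyl group that directs poorly and partial loss of the pivalates in the acidic medium. The fallback moves the oxygenation to the rigid chromone carbonyl, for which this ruthenium-catalysed C5–H hydroxylation is known; it sets out from 2 and comes back at 7. Ketone 2 with HC(OEt)3/HClO4 and then hot water gives 7-hydroxy-4H-chromen-4-one F7. Pivaloylation (PivCl, Et3N, CH2Cl2) gives 4-oxo-4H-chromen-7-yl 2,2-dimethylpropanoate F8. Oxygenation ([RuCl2(p-cymene)]2, PhI(OCOCF3)2, CF3CO2H/(CF3CO)2O, 80 °C) gives 4-oxo-7-(2,2-dimethylpropanoyloxy)-4H-chromen-5-yl trifluoroacetate F9, which water cleaves on work-up to 5-hydroxy-4-oxo-4H-chromen-7-yl 2,2-dimethylpropanoate F10. A second pivaloylation (PivCl, Et3N, DMAP) gives 7.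

**Further compounds**

F1 | step 9 | 5-bromo-2-hydroxy-3-(3-methylbut-2-en-1-yl)benzaldehyde | CC(C)=CCc1cc(Br)cc(C=O)c1O
F2 | step 9 | 5-bromo-3-(3-methylbut-2-en-1-yl)-2-(2-oxopropoxy)benzaldehyde | CC(C)=CCc1cc(Br)cc(C=O)c1OCC(C)=O
F3 | step 9 | 1-[(2S,3R)-5-bromo-3-hydroxy-7-(3-methylbut-2-en-1-yl)-2,3-dihydro-1-benzofuran-2-yl]ethan-1-one | CC(C)=CCc1cc(Br)cc2c1O[C@H](C(C)=O)[C@@H]2O
F4 | step 9 | (2S,3R)-5-bromo-2-(2-hydroxypropan-2-yl)-7-(3-methylbut-2-en-1-yl)-2,3-dihydro-1-benzofuran-3-ol | CC(C)=CCc1cc(Br)cc2c1O[C@H](C(C)(C)O)[C@@H]2O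
F5 | step 10 | [(2S,3S)-3-acetoxy-2-(2-hydroxypropan-2-yl)-7-(3-methylbut-2-en-1-yl)-2,3-dihydro-1-benzofuran-5-yl]boronic acid | CC(C)=CCc1cc(B(O)O)cc2c1O[C@H](C(C)(C)O)[C@H]2OC(C)=O
F6 | step 10 | 2-[(2S,3S)-3-acetoxy-2-(2-hydroxypropan-2-yl)-7-(3-methylbut-2-en-1-yl)-2,3-dihydro-1-benzofuran-5-yl]-4-oxo-3,4-dihydro-2H-chromene-5,7-diyl bis(2,2-dimethylpropanoate), both epimers at the flavanone carbon | CC(C)=CCc1cc(C2CC(=O)c3c(OC(=O)C(C)(C)C)cc(OC(=O)C(C)(C)C)cc3O2)cc2c1O[C@H](C(C)(C)O)[C@H]2OC(C)=O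
F7 | step 3 | 7-hydroxy-4H-chromen-4-one | O=c1ccoc2cc(O)ccc12
F8 | step 3 | 4-oxo-4H-chromen-7-yl 2,2-dimethylpropanoate | CC(C)(C)C(=O)Oc1ccc2c(=O)ccoc2c1
F9 | step 3 | 4-oxo-7-(2,2-dimethylpropanoyloxy)-4H-chromen-5-yl trifluoroacetate | CC(C)(C)C(=O)Oc1cc(OC(=O)C(F)(F)F)c2c(=O)ccoc2c1
F10 | step 3 | 5-hydroxy-4-oxo-4H-chromen-7-yl 2,2-dimethylpropanoate | CC(C)(C)C(=O)Oc1cc(O)c2c(=O)ccoc2c1
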